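The readings were generated by integration for substances that don't exist; the scatter is artificial.

The trap in a fed flask is to compare percentages of the charge and treat the feed as a mere delay, when a step of higher order feels the [starting material] actually standing there.

| flask | starting material | capture agent | remark | time |
|---|---|---|---|---|
| cedar | 0.30 M | 0.015 M | run made earlier |  |
| maple | 0.30 M | 0.022 M | run made earlier |  |
| summer | 0.30 M | 0.0150 M | a single well-mixed tank run continuously and read at steady state, 6.0 min in it on average |  |
| midnight | 0.30 M | 0.0150 M | everything together in a closed stirred flask, run for 6.0 min | 6.0 min |
| noon | 0.30 M (fed, over 4.80 min) | 0.0150 M | a stirred flask in which starting material is dosed at a steady rate over 4.80 min without added volume, worked up at 6.0 min | 6.0 min |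

cedar run (percent of the starting material charged)

| time / min | target / % | starting material / % |
|---|---|---|
| 0.500 | 21.1 | 54.7 |
| 1.50 | 40.0 | 23.1 |
| 3.00 | 46.3 | 11.9 |
| 4.00 | 49.6 | 12.0 |
| 6.00 | 48.5 | 10.8 |

maple run (percent of the starting material charged)

| time / s | target / % | starting material / % |
|---|---|---|
| 10.0 | 5.6 | 78.9 |
| 20.0 | 16.6 | 66.8 |
| 40.0 | 25.4 | 47.1 |
| 80.0 | 37.5 | 25.3 |

(scatter of a reading: 1 percentage point)

- order of the set-ups by the amount of target at the outlet or at the end, in percent of the starting material put in, highest first (summer / midnight / noon)
- amount of target at the outlet or at the end, in percent of the starting material put in, summer
- amount of target at the outlet or at the end, in percent of the starting material put in, midnight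
- amount of target at the outlet or at the end, in percent of the starting material put in, noon

- the stated concentrations are those of everything mixed, before any reaction; amounts are the same in each set-up
- the analysis behind the earlier runs scatters by 1 percentage point, standard deviation
- the feed brings no volume worth counting
- the earlier runs were made in a closed, stirred flask

From the last three cedar readings I read a stall at 11.6% of the charge. The first cedar reading, measured against that stall, gives a relaxation rate of 1.44 /min, and both values carry the scatter. Cedar and maple both hold 0.30 M of starting material, so this pair of runs does not vary it.

The bench rule counts turnovers during the feed: noon gets 6.89 in its 4.80 min, and a one-way first-order step fed evenly stands at the charge divided by that count, here 14.5%. That rule has no floor, but the stall times the count, which is the stall as a share of the rule's level, is 0.799, so I keep the stall in the reckoning. I therefore use the standing level, the stall plus the remaining share divided by the turnovers, the accumulation of a semi-batch feed: 24.4% for noon at the end of the feed. That is 0.0732 M, about a quarter of the 0.30 M with which midnight opens.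

The rule stops again when the feed stops. The tail is 20.0% of the run, or 1.72 turnovers, so I reckon noon ends at 13.9%. I commit to this: if part of the loss goes with the square of [starting material], noon ends above midnight in target.

The forecast gives summer 42%, midnight 48.5% and noon 46.5%, in the order midnight > noon > summer, on the ground “Selectivity looks constant, so dosing gains nothing”.

The flask gives summer 45.7%, midnight 48.3% and noon 52.2%, in the order noon > midnight > summer.

    starting material ⇌ open intermediate (K = 2.00, k = 0.0160 /s)
    open intermediate ⇌ target (K = 2.30, k = 0.230 /s)
    open intermediate + capture agent → trapped intermediate (k = 0.00840 /M/s)
    2 starting material → self-condensation product (k = 0.0110 /M/s)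

Noon holds 26.8% of starting material at the end of the feed against my 24.4%, and 15.0% at 6.00 min against my 13.9%. The neighbouring flask is noon with 1.2 M of starting material. My count of turnovers does not change, so I reckon its standing level at 24.4% again, but that now means 0.293 M, close to midnight's opening 0.30 M. It ends with 43.3% of target, against 52.2% in noon. Self-condensation product, counted by the starting material it holds, is at 6.00 min 9.44% in noon and 26.4% in the neighbour.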